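Germacranolide numbering is used (C12 lactone carbonyl, C11 its methyl-bearing α-carbon, C6 the O-bearing carbon). The lactone ring (O, C12, C11, C7, C6) with the adjoining Z olefin C4=C5 and C3 is read as an opened 8-oxabicyclo[3.2.1]octenone: C12–O–C6–C5=C4–C3 are the six ring atoms of a 3-oxidopyrylium. Its (5+2) cycloaddition with an N-crotonoyl camphorsultam forms C12–C11 and C6–C7 in one operation and sets C6, C7 and C11; the precursors are an achiral acetoxypyranone and a chiral enoyl imide. The C3–C12 bond is later cut by alkoxy-radical fragmentation; a Claisen ring closure and furanone cyclodehydration finish the ten-membered ring.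

Key step: step 5

Assumption: in the uncatalysed cycloaddition the (2R)-bornane-10,2-sultam is taken to direct attack to the Cα-re face of its s-cis enoyl unit (C=O anti to SO2), the usual model for thermal additions to N-enoyl camphorsultams; with the opposite sense the antipodal sultam would be used.

Step 1
Reactants: 1 methyl 3-methylfuran-2-carboxylate
Product: 2 (3-methylfuran-2-yl)methanol
Conditions: LiAlH4, Et2O, 0 °C
Reagents that add atoms: none
Why: Hydride reduction of the ester gives the primary furfuryl alcohol, the furan is inert and no stereocenter is formed.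

Step 2
Reactants: 2 (3-methylfuran-2-yl)methanol
Product: 3 6-hydroxy-4-methyl-2H-pyran-3(6H)-one
Conditions: NBS, NaHCO3, THF/H2O, 0 °C
Reagents that add atoms: water (O)
Why: Achmatowicz rearrangement, in which oxidative opening of the furan to the cis-enedione and hemiacetal closure give the pyranone; its hemiacetal center is racemic and disappears in step 5.

Step 3
Reactants: 3 6-hydroxy-4-methyl-2H-pyran-3(6H)-one
Product: 4 4-methyl-5-oxo-5,6-dihydro-2H-pyran-2-yl acetate
Conditions: Ac2O, pyridine, DMAP (cat.), CH2Cl2, 0 °C
Reagents that add atoms: acetic anhydride (CC(=O)OC(C)=O)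
Why: O-acylation of the lactol installs the leaving group needed for ylide formation.

Step 4
Reactants: 5 (2R)-bornane-10,2-sultam; 6 (E)-but-2-enoyl chloride
Product: 7 N-[(E)-but-2-enoyl]-(2R)-bornane-10,2-sultam
Conditions: NaH, toluene, 0 to 25 °C
Reagents that add atoms: none
Why: N-acylation of the sodium salt of the sultam by the acid chloride should give the enoyl imide with the E geometry unchanged.

Step 5
Reactants: 4 4-methyl-5-oxo-5,6-dihydro-2H-pyran-2-yl acetate; 7 N-[(E)-but-2-enoyl]-(2R)-bornane-10,2-sultam
Product: 9 6-exo-(sultam-carbonyl)-3,7-endo-dimethyl-8-oxabicyclo[3.2.1]oct-3-en-2-one, via oxidopyrylium ylide 8 (not isolated)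
Conditions: iPr2NEt, MeCN, 50 °C, slow addition of 4
Reagents that add atoms: none
Why: Base-induced 1,4-elimination of acetic acid from 4 gives the 3-oxidopyrylium 8, a cyclic carbonyl ylide whose termini are the future C12 (next to the oxide) and C6, and this adds across the enoyl C=C of 7 in a concerted suprafacial (5+2) cycloaddition, the closest precedent being oxidopyrylium–acrylate cycloadditions to 8-oxabicyclo[3.2.1]oct-3-en-2-ones. Two rings close in this one intermolecular event, the oxolane (O, C12, C11, C7, C6; a (3+2) closure across the C–O–C ylide) and the cycloheptenone (C12, C3, C4, C5, C6, C7, C11; the (5+2) closure). Regiochemistry follows the polarisation of the partners, the nucleophilic ylide carbon C12 bonding to the β-carbon C11 and the oxocarbenium-like C6 to the α-carbon C7, as with acrylates. The E geometry of 7 is transferred stereospecifically into the trans C7/C11 relationship and the bridgeheads C6 and C12 are held cis by the ring. The bulky sultam imide is expected to take the exo position away from the enone bridge and leave the small methyl endo, which is the trans C6/C7, trans C7/C11 pattern of the target lactone. Absolute configuration rests on the sultam, which shields the Cα-si face so that C6 bonds to the Cα-re face, and the slow addition of 4 keeps the ylide dilute against its dimerisation.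

Step 6
Reactants: 9 sultam cycloadduct
Product: 10 S-ethyl 3,7-endo-dimethyl-2-oxo-8-oxabicyclo[3.2.1]oct-3-ene-6-exo-carbothioate
Conditions: EtSH, n-BuLi, THF, −20 to 0 °C
Reagents that add atoms: ethanethiol (CCS)
Why: Nucleophilic acyl substitution of the imide by thiolate releases the sultam as leaving group for recovery, the low temperature limiting reversible thia-Michael addition to the enone, and no stereocenter is touched.

Step 7
Reactants: 10 thioester
Product: 11 6-exo-acetyl-3,7-endo-dimethyl-8-oxabicyclo[3.2.1]oct-3-en-2-one
Conditions: MeZnI, PdCl2(PPh3)2 (5 mol %), toluene/THF, 25 °C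
Reagents that add atoms: methylzinc iodide (C[Zn]I)
Why: Fukuyama coupling, a palladium-catalysed acyl substitution of the thioester by the organozinc, should give the methyl ketone while the ring enone, which organozincs do not attack, stays intact.

Step 8
Reactants: 11 methyl ketone
Product: 12 trimethylsilyl enol ether of 11
Conditions: LiN(iPr)2, Me3SiCl, THF, −78 °C
Reagents that add atoms: chlorotrimethylsilane (C[Si](C)(C)Cl)
Why: Kinetic enolisation with internal silyl quench occurs at the acetyl methyl group (C9), since the ring ketone has only a bridgehead and a vinylic α-position and cannot enolise.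

Step 9
Reactants: 12 silyl enol ether; 13 methyl pyruvate
Product: 14 methyl (2R)-2-hydroxy-2-methyl-4-oxo-4-(bicyclic)butanoate
Conditions: Cu(OTf)2 and (R,R)-tBu-box ligand (10 mol %), THF, −78 °C; then 1 M HCl
Reagents that add atoms: none
Why: Copper–bis(oxazoline)-catalysed Mukaiyama aldol, in which pyruvate chelated to the divalent copper complex is attacked on one keto face only, so that the (R,R) ligand is expected to set the 10R tertiary carbinol under catalyst control.

Step 10
Reactants: 14 aldol adduct
Product: 16 (3R,5R)-3-hydroxy-3-methyl-5-(bicyclic)oxolan-2-one, via diol ester 15 (not isolated)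
Conditions: Et2BOMe, NaBH4, THF/MeOH, −78 °C; MeOH/AcOH evaporation; then PPTS, CH2Cl2, 25 °C
Reagents that add atoms: none
Why: Narasaka–Prasad reduction, in which the β-hydroxy ketone is held as a six-membered boron chelate with the carbinol methyl pseudo-equatorial and the smaller ester pseudo-axial so that axial hydride attack should give the 8R alcohol, the enone being inert at −78 °C, after which the γ-hydroxy ester lactonises under mild acid.

Step 11
Reactants: 16 hydroxy lactone
Product: 17 triethylsilyl ether of 16
Conditions: Et3SiOTf, 2,6-lutidine, CH2Cl2, −78 to 0 °C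
Reagents that add atoms: triethylsilyl trifluoromethanesulfonate (CC[Si](CC)(CC)OS(=O)(=O)C(F)(F)F)
Why: Silyl triflate silylation protects the only hydroxyl, the tertiary C10–OH, which must be masked for steps 12 to 14.

Step 12
Reactants: 17 silyl ether
Product: 18 tertiary carbinol (methyl added to the ring ketone C3)
Conditions: MeLi, CeCl3, THF, −78 °C
Reagents that add atoms: methyllithium ([Li]C)
Why: Organocerium 1,2-addition to the only ketone should outrun attack on the hindered α-silyloxy lactone; methyl is expected to enter from the oxygen-bridge face opposite the endo C11 methyl, but this carbinol center is erased in step 13.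

Step 13
Reactants: 18 tertiary carbinol
Product: 20 oxolane methyl acetal bearing the (Z)-2-methyl-3-oxobut-1-enyl chain, via acetoxy acetal 19 (not isolated)
Conditions: PhI(OAc)2, I2, CH2Cl2, tungsten lamp, 25 °C; then MeOH, PPTS, 0 °C
Reagents that add atoms: (diacetoxyiodo)benzene (CC(=O)OI(OC(C)=O)c1ccccc1; acetoxy group of 19), methanol (CO; methoxy group of 20)
Why: Suárez hypoiodite fragmentation, in which the tertiary alkoxy radical undergoes β-scission of the C3–C12 bond because this releases the bicyclic strain and gives an oxygen-stabilised radical that is oxidised to the oxocarbenium ion and trapped, freeing the C3 methyl ketone with the Z C4=C5 geometry fixed by the former ring and leaving C6, C7 and C11 untouched.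

Step 14
Reactants: 20 methyl ketone lactone
Product: 21 ten-membered 1,3-diketone (8-hydroxy, 10-triethylsilyloxy, C12 methyl acetal)
Conditions: LiN(SiMe3)2, THF, 2 mM, −78 to 0 °C
Reagents that add atoms: none
Why: Intramolecular Claisen condensation as a ring-expanding acyl transfer, in which the enolate of the methyl ketone (C2) is the only carbanion that can form, the lactone has no α-hydrogen and the C12 acetal is inert, so attack on the lactone carbonyl C1 with loss of the C8 alkoxide gives the ten-membered β-diketonate whose stability drives the closure.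

Step 15
Reactants: 21 macrocyclic diketone
Product: 22 8-hydroxy furanone with C12 methyl acetal
Conditions: TsOH·H2O, MeOH, 25 °C
Reagents that add atoms: none
Why: Acid removes the silyl ether and the freed C10 hydroxyl adds to the C3 carbonyl and dehydrates (classical 3(2H)-furanone cyclodehydration of an α'-hydroxy-1,3-diketone) to the conjugated furanone as the thermodynamic product, the methyl acetal being retained in methanol.

Step 16
Reactants: 22 8-hydroxy furanone; 23 angelic acid
Product: 25 8-O-angelate with C12 methyl acetal, via mixed anhydride 24 (not isolated)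
Conditions: 2,4,6-Cl3C6H2COCl, Et3N, toluene, 25 °C; then 22, 80 °C
Reagents that add atoms: 2,4,6-trichlorobenzoyl chloride (O=C(Cl)c1c(Cl)cc(Cl)cc1Cl; aroyl group of 24 only)
Why: Yamaguchi-type esterification through the mixed anhydride acylates the C8 hydroxyl with retention under conditions chosen because they should not isomerise the Z angelate to the tiglate.

Step 17
Reactants: 25 angelate methyl acetal
Product: 26 target compound
Conditions: CrO3, H2SO4, H2O/acetone, 0 °C
Reagents that add atoms: water (O)
Why: Jones oxidation, in which aqueous acid hydrolyses the cyclic methyl acetal to the lactol and hexavalent chromium oxidises it to the γ-lactone, the electron-poor olefins and the esters being inert and C11 keeping its configuration, which is also the thermodynamically preferred trans one.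

Compound list

1 | methyl 3-methylfuran-2-carboxylate | COC(=O)c1occc1C | starting material
2 | (3-methylfuran-2-yl)methanol | OCc1occc1C | intermediate
3 | 6-hydroxy-4-methyl-2H-pyran-3(6H)-one (racemic hemiacetal) | OC1OCC(=O)C(C)=C1 | intermediate
4 | 4-methyl-5-oxo-5,6-dihydro-2H-pyran-2-yl acetate (racemic) | CC(=O)OC1OCC(=O)C(C)=C1 | intermediate
5 | (1S)-(−)-2,10-camphorsultam, (2R)-bornane-10,2-sultam | O=S1(=O)N[C@@H]2C[C@H]3CC[C@]2(C1)C3(C)C | starting material
6 | (E)-but-2-enoyl chloride | C/C=C/C(Cl)=O | starting material
7 | N-[(E)-but-2-enoyl]-(2R)-bornane-10,2-sultam | C/C=C/C(=O)N1[C@@H]2C[C@H]3CC[C@]2(CS1(=O)=O)C3(C)C | intermediate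
8 | 4-methyl-3-oxidopyrylium (ylide, not isolated) | Cc1cc[o+]cc1[O-] | intermediate
9 | N-acyl sultam of 3,7-dimethyl-2-oxo-8-oxabicyclo[3.2.1]oct-3-ene-6-carboxylic acid, acyl exo, 7-methyl endo (bicycle C1, C5, C6, C7 are target C12, C6, C7, C11) | O=C1C(C)=C[C@H]2O[C@@H]1[C@@H](C)[C@@H]2C(=O)N3[C@@H]4C[C@H]5CC[C@]4(CS3(=O)=O)C5(C)C | intermediate
10 | S-ethyl 3,7-endo-dimethyl-2-oxo-8-oxabicyclo[3.2.1]oct-3-ene-6-exo-carbothioate | O=C1C(C)=C[C@H]2O[C@@H]1[C@@H](C)[C@@H]2C(=O)SCC | intermediate
11 | 6-exo-acetyl-3,7-endo-dimethyl-8-oxabicyclo[3.2.1]oct-3-en-2-one | O=C1C(C)=C[C@H]2O[C@@H]1[C@@H](C)[C@@H]2C(C)=O | intermediate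
12 | 3,7-endo-dimethyl-6-exo-[1-(trimethylsilyloxy)ethenyl]-8-oxabicyclo[3.2.1]oct-3-en-2-one | O=C1C(C)=C[C@H]2O[C@@H]1[C@@H](C)[C@@H]2C(=C)O[Si](C)(C)C | intermediate
13 | methyl pyruvate | CC(=O)C(=O)OC | starting material
14 | methyl (2R)-2-hydroxy-2-methyl-4-oxo-4-(3,7-endo-dimethyl-2-oxo-8-oxabicyclo[3.2.1]oct-3-en-6-exo-yl)butanoate | O=C1C(C)=C[C@H]2O[C@@H]1[C@@H](C)[C@@H]2C(=O)C[C@@](C)(O)C(=O)OC | intermediate
15 | methyl (2R,4R)-2,4-dihydroxy-2-methyl-4-(bicyclic)butanoate (not isolated) | O=C1C(C)=C[C@H]2O[C@@H]1[C@@H](C)[C@@H]2[C@H](O)C[C@@](C)(O)C(=O)OC | intermediate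
16 | (3R,5R)-3-hydroxy-3-methyl-5-(3,7-endo-dimethyl-2-oxo-8-oxabicyclo[3.2.1]oct-3-en-6-exo-yl)oxolan-2-one | O=C1C(C)=C[C@H]2O[C@@H]1[C@@H](C)[C@@H]2[C@H]3C[C@@](C)(O)C(=O)O3 | intermediate
17 | triethylsilyl ether of 16 | O=C1C(C)=C[C@H]2O[C@@H]1[C@@H](C)[C@@H]2[C@H]3C[C@@](C)(O[Si](CC)(CC)CC)C(=O)O3 | intermediate
18 | 2-hydroxy-2,3,7-trimethyl bicyclic carbinol from 17 (new methyl on the oxygen-bridge face; center erased in step 13) | C[C@@]1(O)C(C)=C[C@H]2O[C@@H]1[C@@H](C)[C@@H]2[C@H]3C[C@@](C)(O[Si](CC)(CC)CC)C(=O)O3 | intermediate
19 | acetoxy acetal: 2-acetoxyoxolane (C12) with 3-methyl (C11), 4-(silyloxy-lactone) (C7) and 5-[(Z)-2-methyl-3-oxobut-1-enyl] (C6); anomer drawn with the acetoxy group trans to the C11 methyl, not isolated | CC(=O)/C(C)=C\[C@H]1O[C@H](OC(C)=O)[C@@H](C)[C@@H]1[C@H]2C[C@@](C)(O[Si](CC)(CC)CC)C(=O)O2 | intermediate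
20 | methyl acetal corresponding to 19 (anomer drawn with OMe trans to the C11 methyl; either anomer serves, the center is erased in step 17) | CC(=O)/C(C)=C\[C@H]1O[C@H](OC)[C@@H](C)[C@@H]1[C@H]2C[C@@](C)(O[Si](CC)(CC)CC)C(=O)O2 | intermediate
21 | ten-membered 1,3-diketone (C1 and C3 ketones, Z-C4=C5, 8R-hydroxy, 10R-triethylsilyloxy, oxolane methyl acetal at C12) | O=C1CC(=O)/C(C)=C\[C@H]2O[C@H](OC)[C@@H](C)[C@@H]2[C@H](O)C[C@@]1(C)O[Si](CC)(CC)CC | intermediate
22 | 8-hydroxy furanone, the 8-deacyl target with C12 as methyl acetal in place of the lactone carbonyl | O[C@@H]1C[C@@]2(C)OC(=CC2=O)/C(C)=C\[C@H]2O[C@H](OC)[C@@H](C)[C@@H]21 | intermediate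
23 | angelic acid, (Z)-2-methylbut-2-enoic acid | C/C=C(/C)C(=O)O | starting material
24 | angelic 2,4,6-trichlorobenzoic anhydride (not isolated) | C/C=C(/C)C(=O)OC(=O)c1c(Cl)cc(Cl)cc1Cl | intermediate
25 | 8-O-angelate of 22 | C/C=C(/C)C(=O)O[C@@H]1C[C@@]2(C)OC(=CC2=O)/C(C)=C\[C@H]2O[C@H](OC)[C@@H](C)[C@@H]21 | intermediate
26 | target compound (6R,7R,8R,10R,11S) | C/C=C(/C)C(=O)O[C@@H]1C[C@@]2(C)OC(=CC2=O)/C(C)=C\[C@H]2OC(=O)[C@@H](C)[C@@H]21 | target

Total step count: 17. Longest linear sequence: 16 steps (steps 1 to 3 and 5 to 17); step 4 is a one-step side branch.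

Steps most likely to fail

Step 5. The ylide may dimerise faster than it adds to the hindered β-substituted imide, and exo placement of the acyl group or π-facial discrimination may be incomplete. The fallback gives up auxiliary control and resolves through the catalyst-controlled aldol. It sets out from 4, which is treated with iPr2NEt in a large excess of (E)-pent-3-en-2-one as cosolvent; the excess of this cheap acceptor suppresses dimerisation and the exo-acetyl adduct should form as the racemate, that is 11 together with its enantiomer ent-11 F1. The conditions of step 8 convert both into 12 and the enantiomeric silyl enol ether ent-12 F2. The (R,R) copper catalyst of step 9 then sets 10R in both, so that the two enantiomers become the diastereomers 14 and the bicycle-epimeric aldol F3, which are separated on silica. The route is rejoined at 14.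

Step 14. The ten-membered transition state may lose to intermolecular condensation, or the enolate may be quenched by proton exchange before it reaches the hindered lactone carbonyl. The fallback generates the enolate reductively and irreversibly. It sets out from 20, whose methyl ketone is converted with Me3SiOTf and Et3N into the silyloxydiene F4 and then with NBS into the bromomethyl ketone F5. SmI2 in THF at −78 °C under high dilution forms the samarium enolate under neutral conditions, and its Reformatsky-type intramolecular acyl substitution on the lactone should give 21, where the route is rejoined.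

Step 10. Hydride may be delivered to the other face of the boron chelate if the ester rather than the methyl group sits pseudo-equatorial, so that the 8S alcohol predominates. The fallback corrects C8 by inversion during ring closure instead of by the reduction. It sets out from 14, and the 8S diol ester 8-epi-15 F6 is saponified with LiOH in THF/H2O at 0 °C to the hydroxy acid F7. After careful neutralisation this is closed with PPh3 and diisopropyl azodicarboxylate in a Mitsunobu lactonisation, in which the carboxylate displaces the activated C8 oxygen with inversion to give 16, where the route is rejoined.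

Further compounds

F1 | step 5 | ent-11, enantiomer of 6-exo-acetyl-3,7-endo-dimethyl-8-oxabicyclo[3.2.1]oct-3-en-2-one | O=C1C(C)=C[C@@H]2O[C@H]1[C@H](C)[C@H]2C(C)=O
F2 | step 5 | ent-12, enantiomeric trimethylsilyl enol ether | O=C1C(C)=C[C@@H]2O[C@H]1[C@H](C)[C@H]2C(=C)O[Si](C)(C)C
F3 | step 5 | diastereomer of 14 with the antipodal bicycle and the 2R carbinol | O=C1C(C)=C[C@@H]2O[C@H]1[C@H](C)[C@H]2C(=O)C[C@@](C)(O)C(=O)OC
F4 | step 14 | trimethylsilyl enol ether (silyloxydiene) of 20 | C=C(O[Si](C)(C)C)/C(C)=C\[C@H]1O[C@H](OC)[C@@H](C)[C@@H]1[C@H]2C[C@@](C)(O[Si](CC)(CC)CC)C(=O)O2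
F5 | step 14 | bromomethyl ketone derived from 20 | BrCC(=O)/C(C)=C\[C@H]1O[C@H](OC)[C@@H](C)[C@@H]1[C@H]2C[C@@](C)(O[Si](CC)(CC)CC)C(=O)O2
F6 | step 10 | 8-epi-15, methyl (2R,4S)-2,4-dihydroxy-2-methyl-4-(bicyclic)butanoate | O=C1C(C)=C[C@H]2O[C@@H]1[C@@H](C)[C@@H]2[C@@H](O)C[C@@](C)(O)C(=O)OC
F7 | step 10 | (2R,4S)-2,4-dihydroxy-2-methyl-4-(bicyclic)butanoic acid | O=C1C(C)=C[C@H]2O[C@@H]1[C@@H](C)[C@@H]2[C@@H](O)C[C@@](C)(O)C(=O)O
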